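**Retrosynthetic overview**
- Last bond: the benzylic aryl ether C–O, made by Mitsunobu inversion of an (R)-benzylic alcohol on the bicyclic lactone with the 7-OH of (S)-pinocembrin; the flavanone rings come in intact.
- Bicyclic lactone: both rings close in one operation from an acyclic 1-phenylhex-5-ene-1,2,4-triol by PdCl2-catalysed oxycarbonylation, the tetrahydrofuran ring first (5-exo oxypalladation), then the γ-lactone ring (CO insertion and capture by the allylic OH).
- Ene-triol: from a β-hydroxy ynone by 1,3-syn reduction, desilylation and semi-hydrogenation.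
- Key C–C bond (CH2–CHOH): Felkin-controlled Mukaiyama aldol between O-TBS-(R)-mandelaldehyde and the enol silane of 4-(trimethylsilyl)but-3-yn-2-one.
- Stereocentres: benzylic carbon from (R)-mandelate (inverted at the end), adjacent carbinol by 1,2-induction, allylic carbinol by 1,3-induction, ring-fusion carbon by the cis-fusion requirement, flavanone C2 from pinocembrin.

Assumption: methyl (R)-mandelate, 4-(trimethylsilyl)but-3-yn-2-one and natural (S)-pinocembrin are bought as such; locants in the Why lines are those of the compound named in that step.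

**Route**

Step 1
Reactants: 1 methyl (2R)-2-hydroxy-2-phenylacetate (methyl (R)-mandelate)
Product: 2 methyl (2R)-2-[(tert-butyldimethylsilyl)oxy]-2-phenylacetate
Conditions: TBSCl, imidazole, DMF, 0 °C to rt
Reagents that add atoms: tert-butyldimethylsilyl chloride (TBSCl), CC(C)(C)[Si](C)(C)Cl
Why: O-silylation (silyl ether formation) under imidazole catalysis leaves the benzylic stereocentre untouched and installs a non-chelating group for the later Felkin-controlled addition.

Step 2
Reactants: 2 methyl (2R)-2-[(tert-butyldimethylsilyl)oxy]-2-phenylacetate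
Product: 3 (2R)-2-[(tert-butyldimethylsilyl)oxy]-2-phenylacetaldehyde
Conditions: i-Bu2AlH (1.1 equiv), CH2Cl2, −78 °C; MeOH, then aq. KNaC4H4O6 (potassium sodium tartrate); crude aldehyde used at once
Reagents that add atoms: none
Why: Partial ester reduction with i-Bu2AlH stops at the aldehyde because the tetrahedral aluminium acetal survives at −78 °C, and immediate use of the crude α-silyloxy aldehyde avoids epimerisation.

Step 3
Reactants: 4 4-(trimethylsilyl)but-3-yn-2-one
Product: 6 trimethyl{[4-(trimethylsilyl)but-1-en-3-yn-2-yl]oxy}silane, via lithium enolate 5 (not isolated)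
Conditions: LiN(i-Pr)2, THF, −78 °C; then Me3SiCl, −78 to 0 °C; pentane, filtration, distillation
Reagents that add atoms: chlorotrimethylsilane (Me3SiCl), C[Si](C)(C)Cl
Why: Kinetic deprotonation at the only enolisable position followed by O-silylation of the lithium enolate (silyl enol ether formation) gives the nucleophile for the Mukaiyama aldol.

Step 4
Reactants: 3 (2R)-2-[(tert-butyldimethylsilyl)oxy]-2-phenylacetaldehyde; 6 trimethyl{[4-(trimethylsilyl)but-1-en-3-yn-2-yl]oxy}silane
Product: 7 (5S,6R)-6-[(tert-butyldimethylsilyl)oxy]-5-hydroxy-6-phenyl-1-(trimethylsilyl)hex-1-yn-3-one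
Conditions: BF3·OEt2 (1.1 equiv), CH2Cl2, −78 °C; aq. NaHCO3; minor syn isomer removed on silica
Reagents that add atoms: none
Why: Mukaiyama aldol addition under a non-chelating Lewis acid follows the polar Felkin–Anh model, so the enol silane attacks anti to the OTBS group past the small hydrogen and sets the new 5S carbinol anti to the 6R silyl ether.

Step 5
Reactants: 7 (5S,6R)-6-[(tert-butyldimethylsilyl)oxy]-5-hydroxy-6-phenyl-1-(trimethylsilyl)hex-1-yn-3-one
Product: 9 (1R,2S,4R)-1-[(tert-butyldimethylsilyl)oxy]-1-phenyl-6-(trimethylsilyl)hex-5-yne-2,4-diol, via diethylboron chelate 8 (not isolated)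
Conditions: Et2BOMe, THF/MeOH (4:1), −78 °C; then NaBH4, −78 °C; AcOH; MeOH co-evaporation
Reagents that add atoms: none
Why: Narasaka–Prasad reduction, in which the six-membered boron chelate of the β-hydroxy ketone is attacked by external hydride from the axial direction, gives the 1,3-syn diol and sets the 4R propargylic centre.

Step 6
Reactants: 9 (1R,2S,4R)-1-[(tert-butyldimethylsilyl)oxy]-1-phenyl-6-(trimethylsilyl)hex-5-yne-2,4-diol
Product: 10 (1R,2S,4R)-1-phenylhex-5-yne-1,2,4-triol
Conditions: Bu4NF (3 equiv), THF, 0 °C to rt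
Reagents that add atoms: none
Why: Fluoride-mediated desilylation cleaves both the alkynyl C–Si bond and the secondary silyl ether without touching any stereocentre.

Step 7
Reactants: 10 (1R,2S,4R)-1-phenylhex-5-yne-1,2,4-triol
Product: 11 (1R,2S,4R)-1-phenylhex-5-ene-1,2,4-triol
Conditions: H2 (1 atm), Pd on CaCO3 poisoned with Pb(OAc)2, quinoline, EtOAc, rt, stopped after 1 equiv H2
Reagents that add atoms: none
Why: Lindlar semi-hydrogenation takes the terminal alkyne to the vinyl group and stops there, and the benzylic C–O bonds are inert to the poisoned catalyst.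

Step 8
Reactants: 11 (1R,2S,4R)-1-phenylhex-5-ene-1,2,4-triol
Product: 12 (3aR,5S,6aR)-5-[(R)-hydroxy(phenyl)methyl]tetrahydrofuro[3,2-b]furan-2(3H)-one
Conditions: PdCl2 (10 mol %), CuCl2 (3 equiv), NaOAc (3 equiv), CO (1 atm), AcOH, rt
Reagents that add atoms: carbon monoxide, [C-]#[O+]
Why: In this oxycarbonylation (alkoxypalladation, CO insertion, lactonisation) the 2-OH adds 5-exo to the alkene activated by divalent palladium, and only the adduct with the new C–O bond cis to the allylic 4-OH can close the lactone, which fixes the 3aR centre and places the side chain on the convex face.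

Step 9
Reactants: 12 (3aR,5S,6aR)-5-[(R)-hydroxy(phenyl)methyl]tetrahydrofuro[3,2-b]furan-2(3H)-one; 13 (2S)-5,7-dihydroxy-2-phenyl-2,3-dihydro-4H-chromen-4-one ((S)-pinocembrin)
Product: 14 (2S)-5-hydroxy-7-{(S)-[(3aR,5S,6aR)-2-oxohexahydrofuro[3,2-b]furan-5-yl](phenyl)methoxy}-2-phenyl-2,3-dihydro-4H-chromen-4-one (CNP0152032.1)
Conditions: PPh3, DIAD, THF, 0 °C to rt (DIAD added last)
Reagents that add atoms: none
Why: In this Mitsunobu etherification the 7-OH of 13 (the acidic phenol; the 5-OH is locked in a hydrogen bond to the ketone) displaces the oxyphosphonium of the benzylic alcohol by SN2 with inversion (R to S), while the neutral conditions leave the lactone and the flavanone centre alone.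

**Compound list**
1 | methyl (2R)-2-hydroxy-2-phenylacetate | COC(=O)[C@H](O)c1ccccc1 | starting material
2 | methyl (2R)-2-[(tert-butyldimethylsilyl)oxy]-2-phenylacetate | COC(=O)[C@H](O[Si](C)(C)C(C)(C)C)c1ccccc1 | intermediate
3 | (2R)-2-[(tert-butyldimethylsilyl)oxy]-2-phenylacetaldehyde | O=C[C@H](O[Si](C)(C)C(C)(C)C)c1ccccc1 | intermediate
4 | 4-(trimethylsilyl)but-3-yn-2-one | CC(=O)C#C[Si](C)(C)C | starting material
5 | lithium 4-(trimethylsilyl)but-1-en-3-yn-2-olate | [Li]OC(=C)C#C[Si](C)(C)C | intermediate (not isolated)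
6 | trimethyl{[4-(trimethylsilyl)but-1-en-3-yn-2-yl]oxy}silane | C=C(O[Si](C)(C)C)C#C[Si](C)(C)C | intermediate
7 | (5S,6R)-6-[(tert-butyldimethylsilyl)oxy]-5-hydroxy-6-phenyl-1-(trimethylsilyl)hex-1-yn-3-one | C[Si](C)(C)C#CC(=O)C[C@H](O)[C@H](O[Si](C)(C)C(C)(C)C)c1ccccc1 | intermediate
8 | (5S,6R)-6-[(tert-butyldimethylsilyl)oxy]-5-[(diethylboranyl)oxy]-6-phenyl-1-(trimethylsilyl)hex-1-yn-3-one (boron chelated by the ketone) | CCB(CC)O[C@@H](CC(=O)C#C[Si](C)(C)C)[C@H](O[Si](C)(C)C(C)(C)C)c1ccccc1 | intermediate (not isolated)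
9 | (1R,2S,4R)-1-[(tert-butyldimethylsilyl)oxy]-1-phenyl-6-(trimethylsilyl)hex-5-yne-2,4-diol | C[Si](C)(C)C#C[C@H](O)C[C@H](O)[C@H](O[Si](C)(C)C(C)(C)C)c1ccccc1 | intermediate
10 | (1R,2S,4R)-1-phenylhex-5-yne-1,2,4-triol | C#C[C@H](O)C[C@H](O)[C@H](O)c1ccccc1 | intermediate
11 | (1R,2S,4R)-1-phenylhex-5-ene-1,2,4-triol | C=C[C@H](O)C[C@H](O)[C@H](O)c1ccccc1 | intermediate
12 | (3aR,5S,6aR)-5-[(R)-hydroxy(phenyl)methyl]tetrahydrofuro[3,2-b]furan-2(3H)-one | O=C1C[C@H]2O[C@H]([C@H](O)c3ccccc3)C[C@H]2O1 | intermediate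
13 | (2S)-5,7-dihydroxy-2-phenyl-2,3-dihydro-4H-chromen-4-one ((S)-pinocembrin) | Oc1cc(O)c2c(c1)O[C@H](c1ccccc1)CC2=O | starting material
14 | (2S)-5-hydroxy-7-{(S)-[(3aR,5S,6aR)-2-oxohexahydrofuro[3,2-b]furan-5-yl](phenyl)methoxy}-2-phenyl-2,3-dihydro-4H-chromen-4-one | O=C1C[C@H]2O[C@H]([C@@H](Oc3cc(O)c4c(c3)O[C@H](c3ccccc3)CC4=O)c3ccccc3)C[C@H]2O1 | target

**Step count and risks**
Total: 9 steps. Longest linear sequence: 8 steps (1 → 2 → 3 → 7 → 9 → 10 → 11 → 12 → 14); step 3 is a one-step side branch.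

The three steps most likely to fail:

Step 4 (aldol: epimerisable aldehyde, anti selectivity may be only moderate). The fallback sets out from aldehyde 3 and comes back at ene-triol 11. Reagent-controlled allylboration of 3 with (−)-Ipc2B(allyl) (the enantiomer that turns benzaldehyde into (S)-1-phenylbut-3-en-1-ol; Et2O, −78 °C, then NaOH/H2O2) gives (1R,2S)-1-[(tert-butyldimethylsilyl)oxy]-1-phenylpent-4-en-2-ol F1. Boc2O and DMAP convert it to tert-butyl (1R,2S)-1-[(tert-butyldimethylsilyl)oxy]-1-phenylpent-4-en-2-yl carbonate F2. IBr in toluene at −85 °C cyclises this to the cis iodocarbonate (4R,6S)-4-(iodomethyl)-6-{(R)-[(tert-butyldimethylsilyl)oxy](phenyl)methyl}-1,3-dioxan-2-one F3, which fixes the 1,3-syn relationship. K2CO3 in MeOH at 0 °C gives (1R,2S)-1-[(tert-butyldimethylsilyl)oxy]-3-[(2R)-oxiran-2-yl]-1-phenylpropan-2-ol F4. Excess dimethylsulfonium methylide (Me3SI, n-BuLi, THF) opens the epoxide to the allylic alcohol (1R,2S,4R)-1-[(tert-butyldimethylsilyl)oxy]-1-phenylhex-5-ene-2,4-diol F5, and Bu4NF then delivers 11.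

Step 8 (oxycarbonylation: catalyst turnover, possible competition from the benzylic OH). The fallback sets out from 11 and comes back at 12. Cross-metathesis of 11 with methyl acrylate (second-generation Hoveyda–Grubbs catalyst, CH2Cl2, 40 °C) gives methyl (2E,4R,6S,7R)-4,6,7-trihydroxy-7-phenylhept-2-enoate F6. Catalytic DBU in CH2Cl2 then promotes reversible oxa-Michael addition of the 6-OH; only the adduct cis to the 4-OH lactonises, so the equilibrium drains into 12.

Step 9 (Mitsunobu at a hindered secondary benzylic alcohol). The fallback sets out from 12 and comes back at 14. MsCl and Et3N in CH2Cl2 at −20 °C give, with retention, (R)-phenyl[(3aR,5S,6aR)-2-oxohexahydrofuro[3,2-b]furan-5-yl]methyl methanesulfonate F7. Displacement by the 7-phenoxide of 13 (Cs2CO3, 1 equiv, DMF, 0 °C to rt) proceeds by SN2 with inversion to 14; the base is kept stoichiometric and cold to avoid opening the flavanone.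

**Further compounds**
F1 | step 4 | (1R,2S)-1-[(tert-butyldimethylsilyl)oxy]-1-phenylpent-4-en-2-ol | C=CC[C@H](O)[C@H](O[Si](C)(C)C(C)(C)C)c1ccccc1
F2 | step 4 | tert-butyl (1R,2S)-1-[(tert-butyldimethylsilyl)oxy]-1-phenylpent-4-en-2-yl carbonate | C=CC[C@H](OC(=O)OC(C)(C)C)[C@H](O[Si](C)(C)C(C)(C)C)c1ccccc1
F3 | step 4 | (4R,6S)-4-(iodomethyl)-6-{(R)-[(tert-butyldimethylsilyl)oxy](phenyl)methyl}-1,3-dioxan-2-one | IC[C@H]1C[C@@H]([C@H](O[Si](C)(C)C(C)(C)C)c2ccccc2)OC(=O)O1
F4 | step 4 | (1R,2S)-1-[(tert-butyldimethylsilyl)oxy]-3-[(2R)-oxiran-2-yl]-1-phenylpropan-2-ol | C1O[C@@H]1C[C@H](O)[C@H](O[Si](C)(C)C(C)(C)C)c1ccccc1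
F5 | step 4 | (1R,2S,4R)-1-[(tert-butyldimethylsilyl)oxy]-1-phenylhex-5-ene-2,4-diol | C=C[C@H](O)C[C@H](O)[C@H](O[Si](C)(C)C(C)(C)C)c1ccccc1
F6 | step 8 | methyl (2E,4R,6S,7R)-4,6,7-trihydroxy-7-phenylhept-2-enoate | COC(=O)/C=C/[C@H](O)C[C@H](O)[C@H](O)c1ccccc1
F7 | step 9 | (R)-phenyl[(3aR,5S,6aR)-2-oxohexahydrofuro[3,2-b]furan-5-yl]methyl methanesulfonate | O=C1C[C@H]2O[C@H]([C@H](OS(C)(=O)=O)c3ccccc3)C[C@H]2O1
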